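Ring A is not taken from an aromatic starting material but annulated onto ring C. In the chroman, C5 bears a free hydroxyl beside C4a and C7 a methyl ether; these two carbons map onto the oxygenated carbons of 1,3-dimethoxy-1-(trimethylsilyloxy)buta-1,3-diene, whose ketene-acetal carbon becomes C5 and whose methylene end becomes C8. The key step joins this diene to the enone carbons C4a and C8a of a racemic 3-aryl-5-(phenylsulfinyl)-2,3-dihydropyran-4-one that already carries the prenylated, silyl-protected ring B: it forms C4a–C5 and C8–C8a and aromatises ring A by expelling benzenesulfenic acid and methanol. Dynamic kinetic transfer hydrogenation of the resulting isoflavanone then sets C3 and C4 cis.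

Key step: step 8

Remark: the SMILES is read as the cis (3R,4R) isoflavan-4-ol; every compound that still has the C4 ketone is racemic at C3, which stays labile until step 10; Ar stands for 2-methoxy-5-(3-methylbut-2-en-1-yl)-4-[(triisopropylsilyl)oxy]phenyl.

Step 1
Reactants: 1 4-bromo-3-methoxyphenol; 2 prenyl bromide
Product: 3 4-bromo-5-methoxy-2-(3-methylbut-2-en-1-yl)phenol
Conditions: NaH, toluene, 0 → 25 °C; then 2, 25 °C
Reagents that add atoms: prenyl bromide (2), CC(C)=CCBr
Why: Ortho C-alkylation of a sodium phenoxide held as a tight ion pair in a non-polar solvent, a known route to ortho-prenylphenols, should favour C6 because C2 is flanked by hydroxyl and methoxy and the para position carries bromine; the O-prenyl ether by-product is removed by chromatography.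

Step 2
Reactants: 3 4-bromo-5-methoxy-2-(3-methylbut-2-en-1-yl)phenol; 4 chlorotriisopropylsilane
Product: 5 [4-bromo-5-methoxy-2-(3-methylbut-2-en-1-yl)phenoxy]triisopropylsilane
Conditions: i-Pr3SiCl, imidazole, DMF, 25 → 40 °C
Reagents that add atoms: chlorotriisopropylsilane (4), CC(C)[Si](Cl)(C(C)C)C(C)C
Why: Imidazole-promoted silylation of a phenol; the triisopropylsilyl ether is chosen because it should withstand the lithium amide, sulfinyl carbanion and amide acetal steps better than a smaller silyl group, and it still falls to fluoride at the end.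

Step 3
Reactants: 5 [4-bromo-5-methoxy-2-(3-methylbut-2-en-1-yl)phenoxy]triisopropylsilane; 6 ethyl bromoacetate
Product: 7 ethyl 2-Ar-acetate
Conditions: BrZnCH2CO2Et (1.5 equiv, from 6 and activated Zn, THF, 40 °C), Pd(dba)2 (2 mol%), P(t-Bu)3 (2 mol%), THF, 25 → 50 °C
Reagents that add atoms: ethyl bromoacetate (6), CCOC(=O)CBr
Why: Pd-catalysed α-arylation of an ester through its zinc enolate (Negishi-type coupling of a Reformatsky reagent) runs under neutral conditions that spare the aryl silyl ether and the prenyl group, and the bulky electron-rich phosphine suits the electron-rich, ortho-substituted bromide.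

Step 4
Reactants: 7 ethyl 2-Ar-acetate; 8 formaldehyde
Product: 9 racemic ethyl 3-hydroxy-2-Ar-propanoate
Conditions: LiN(i-Pr)2 (1.1 equiv), THF, −78 °C; CH2O (monomer in THF from cracked paraformaldehyde, 3 equiv), −78 → −30 °C; aq. NH4Cl at −30 °C
Reagents that add atoms: formaldehyde (8), C=O
Why: Aldol addition of the lithium ester enolate to monomeric formaldehyde (hydroxymethylation) can occur only once on the monoanion, and the cold quench avoids retro-aldol and dehydration; the new centre is racemic and becomes the labile C3.

Step 5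
Reactants: 9 racemic ethyl 3-hydroxy-2-Ar-propanoate; 10 methyl phenyl sulfoxide
Product: 11 4-hydroxy-3-Ar-1-(phenylsulfinyl)butan-2-one (mixture of diastereomers)
Conditions: PhS(O)CH3 (3.3 equiv), LiN(i-Pr)2 (3.3 equiv), THF, −78 °C; then 9, −78 → −30 °C; aq. NH4Cl; crude product used directly
Reagents that add atoms: methyl phenyl sulfoxide (10), CS(=O)c1ccccc1
Why: Acyl substitution of an ester by an α-sulfinyl carbanion (Claisen-type β-keto sulfoxide synthesis), in which the first equivalent makes a lithium alkoxide that cannot be eliminated and disfavours deprotonation at the benzylic carbon, the second adds to the ester and the third deprotonates the acidic product and so shields it from further attack.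

Step 6
Reactants: 11 4-hydroxy-3-Ar-1-(phenylsulfinyl)butan-2-one; 12 N,N-dimethylformamide dimethyl acetal
Product: 14 racemic 3-Ar-5-(phenylsulfinyl)-2,3-dihydro-4H-pyran-4-one, via enaminone 13 (not isolated)
Conditions: Me2NCH(OMe)2 (1.3 equiv), THF, 25 °C; evaporate; AcOH, THF, 50 °C
Reagents that add atoms: N,N-dimethylformamide dimethyl acetal (12), COC(OC)N(C)C
Why: Amide acetal condensation at the methylene flanked by carbonyl and sulfinyl gives the enaminone, and acid-promoted addition–elimination by the primary hydroxyl (6-endo attack, loss of Me2NH) closes the ring as in the enaminone route to chromones and sulfinylchromones; the methine C3 cannot condense, and acid sequesters the amine that could otherwise open the ring by elimination at C3.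

Step 7
Reactants: 15 methyl (E)-3-methoxybut-2-enoate; 16 chlorotrimethylsilane
Product: 17 (1Z)-1,3-dimethoxy-1-(trimethylsilyloxy)buta-1,3-diene (Brassard diene)
Conditions: LiN(i-Pr)2 (1.1 equiv), THF, −78 °C; Me3SiCl, −78 → 25 °C; filtration, distillation
Reagents that add atoms: chlorotrimethylsilane (16), C[Si](C)(C)Cl
Why: γ-Deprotonation of the β-methoxy enoate and O-silylation of the dienolate is the standard preparation of this ketene acetal diene; its ketene acetal geometry is irrelevant because that carbon becomes aromatic.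

Step 8
Reactants: 14 racemic 3-Ar-5-(phenylsulfinyl)-2,3-dihydro-4H-pyran-4-one; 17 (1Z)-1,3-dimethoxy-1-(trimethylsilyloxy)buta-1,3-diene
Product: 20 racemic 5-hydroxy-7-methoxy-3-Ar-chroman-4-one, via sulfinyl cycloadduct 18 (not isolated), via 5-O-trimethylsilyl ether 19 (not isolated)
Conditions: 17 (3 equiv), toluene, 25 → 90 °C; then 1 M HCl, THF, 0 °C
Reagents that add atoms: (1Z)-1,3-dimethoxy-1-(trimethylsilyloxy)buta-1,3-diene (17), C=C(OC)/C=C(/OC)O[Si](C)(C)C
Why: The electron-rich diene attacks C6 of enone 14 (the β-carbon, future C8a, activated by both carbonyl and sulfinyl) with its CH2 terminus and bonds to the sulfinyl-bearing α-carbon (future C4a) with its ketene-acetal carbon, either as a concerted suprafacial [4+2] cycloaddition or as a Mukaiyama–Michael addition followed by Claisen-type closure, to give cis-fused adduct 18. The closest known reaction type is the cycloaddition–aromatisation of this diene with sulfinyl- or halo-substituted quinones and enones, together with siloxydiene additions to 3-activated chromones. Ring A is closed by (4+2) annulation with both new bonds (C4a–C5 and C8–C8a) on the same face of the former C5=C6 bond, so the sulfinyl group and the C8a hydrogen are cis; thermal syn elimination of PhSOH restores C4a=C8a, 1,4-loss of methanol from the mixed ketal gives aromatic silyl ether 19, and dilute acid frees phenol 20. No stereocentre is created, since the centres of 18 vanish on aromatisation and C3 stays racemic. The step needs regioselectivity (hydroxyl at C5, methyl ether at C7) and aromatisation with ring C intact; the first follows from matching the nucleophilic diene terminus with the β-carbon, and the second from the quaternary sulfinyl carbon, which blocks enolisation toward C8a (no retro-oxa-Michael opening) and leaves by a cycloelimination that needs no acidic hydrogen at C8a.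

Step 9
Reactants: 20 racemic 5-hydroxy-7-methoxy-3-Ar-chroman-4-one; 21 tert-butylchlorodimethylsilane
Product: 22 racemic 5-[(tert-butyldimethylsilyl)oxy]-7-methoxy-3-Ar-chroman-4-one
Conditions: t-BuMe2SiCl (1.5 equiv), imidazole, DMAP (cat.), DMF, 45 °C
Reagents that add atoms: tert-butylchlorodimethylsilane (21), CC(C)(C)[Si](C)(C)Cl
Why: Imidazole-promoted silylation, warmed because the 5-hydroxyl is hydrogen-bonded to the ketone, removes the chelating phenol that would deactivate the carbonyl toward hydride transfer and installs a group that leaves together with the ring B silyl ether.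

Step 10
Reactants: 22 racemic 5-[(tert-butyldimethylsilyl)oxy]-7-methoxy-3-Ar-chroman-4-one
Product: 23 (3R,4R)-5-[(tert-butyldimethylsilyl)oxy]-7-methoxy-3-Ar-chroman-4-ol (3,4-cis)
Conditions: RuCl(p-cymene)[(R,R)-TsDPEN] (2 mol%), HCO2H/Et3N (5:2), EtOAc, 40 °C
Reagents that add atoms: none
Why: Noyori–Ikariya asymmetric transfer hydrogenation under dynamic kinetic resolution, in which Et3N interconverts the C3 enantiomers through the enol and the (R,R) catalyst reduces one of them faster with hydride delivered anti to the 3-aryl group, should give the cis (3R,4R) alcohol in the sense known for chroman-4-ones and isoflavanones; the prenyl alkene is inert to the ruthenium hydride.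

Step 11
Reactants: 23 (3R,4R)-5-[(tert-butyldimethylsilyl)oxy]-7-methoxy-3-Ar-chroman-4-ol
Product: 24 (3R,4R)-3-[4-hydroxy-2-methoxy-5-(3-methylbut-2-en-1-yl)phenyl]-7-methoxychroman-4,5-diol (target)
Conditions: Bu4NF (2.5 equiv), AcOH (2.5 equiv), THF, 0 → 25 °C
Reagents that add atoms: none
Why: Fluoride cleavage of both aryl silyl ethers under acetic acid buffering is mild enough to leave the electron-rich benzylic C4 alcohol un-ionised and C3 and C4 untouched.

Compound list
1 | 4-bromo-3-methoxyphenol | COc1cc(O)ccc1Br | starting material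
2 | prenyl bromide (1-bromo-3-methylbut-2-ene) | CC(C)=CCBr | starting material
3 | 4-bromo-5-methoxy-2-(3-methylbut-2-en-1-yl)phenol | COc1cc(O)c(CC=C(C)C)cc1Br | intermediate
4 | chlorotriisopropylsilane | CC(C)[Si](Cl)(C(C)C)C(C)C | starting material
5 | [4-bromo-5-methoxy-2-(3-methylbut-2-en-1-yl)phenoxy]triisopropylsilane | COc1cc(O[Si](C(C)C)(C(C)C)C(C)C)c(CC=C(C)C)cc1Br | intermediate
6 | ethyl bromoacetate | CCOC(=O)CBr | starting material
7 | ethyl 2-{2-methoxy-5-(3-methylbut-2-en-1-yl)-4-[(triisopropylsilyl)oxy]phenyl}acetate | CCOC(=O)Cc1cc(CC=C(C)C)c(O[Si](C(C)C)(C(C)C)C(C)C)cc1OC | intermediate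
8 | formaldehyde (monomer, from commercial paraformaldehyde) | C=O | starting material
9 | racemic ethyl 3-hydroxy-2-{2-methoxy-5-(3-methylbut-2-en-1-yl)-4-[(triisopropylsilyl)oxy]phenyl}propanoate | CCOC(=O)C(CO)c1cc(CC=C(C)C)c(O[Si](C(C)C)(C(C)C)C(C)C)cc1OC | intermediate
10 | methyl phenyl sulfoxide (racemic) | CS(=O)c1ccccc1 | starting material
11 | 4-hydroxy-3-{2-methoxy-5-(3-methylbut-2-en-1-yl)-4-[(triisopropylsilyl)oxy]phenyl}-1-(phenylsulfinyl)butan-2-one (diastereomer mixture, racemic) | O=C(CS(=O)c1ccccc1)C(CO)c1cc(CC=C(C)C)c(O[Si](C(C)C)(C(C)C)C(C)C)cc1OC | intermediate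
12 | N,N-dimethylformamide dimethyl acetal | COC(OC)N(C)C | starting material
13 | 1-(dimethylamino)-5-hydroxy-4-Ar-2-(phenylsulfinyl)pent-1-en-3-one (enaminone, not isolated) | CN(C)C=C(C(=O)C(CO)c1cc(CC=C(C)C)c(O[Si](C(C)C)(C(C)C)C(C)C)cc1OC)S(=O)c1ccccc1 | intermediate
14 | racemic 3-{2-methoxy-5-(3-methylbut-2-en-1-yl)-4-[(triisopropylsilyl)oxy]phenyl}-5-(phenylsulfinyl)-2,3-dihydro-4H-pyran-4-one (diastereomer mixture at sulfur) | O=C1C(S(=O)c2ccccc2)=COCC1c1cc(CC=C(C)C)c(O[Si](C(C)C)(C(C)C)C(C)C)cc1OC | intermediate
15 | methyl (E)-3-methoxybut-2-enoate | COC(=O)/C=C(\C)OC | starting material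
16 | chlorotrimethylsilane | C[Si](C)(C)Cl | starting material
17 | (1Z)-1,3-dimethoxy-1-(trimethylsilyloxy)buta-1,3-diene (Brassard diene) | C=C(OC)/C=C(/OC)O[Si](C)(C)C | intermediate
18 | cis-fused cycloadduct: 5,7-dimethoxy-4a-(phenylsulfinyl)-5-(trimethylsilyloxy)-3-Ar-2,3,4a,5,8,8a-hexahydrochromen-4-one (diastereomer mixture, not isolated) | O=C1C(c3cc(CC=C(C)C)c(O[Si](C(C)C)(C(C)C)C(C)C)cc3OC)COC2CC(OC)=CC(OC)(O[Si](C)(C)C)C12S(=O)c1ccccc1 | intermediate
19 | racemic 7-methoxy-5-(trimethylsilyloxy)-3-Ar-chroman-4-one (not isolated) | COc1cc(O[Si](C)(C)C)c2c(c1)OCC(c1cc(CC=C(C)C)c(O[Si](C(C)C)(C(C)C)C(C)C)cc1OC)C2=O | intermediate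
20 | racemic 5-hydroxy-7-methoxy-3-{2-methoxy-5-(3-methylbut-2-en-1-yl)-4-[(triisopropylsilyl)oxy]phenyl}chroman-4-one | COc1cc(O)c2c(c1)OCC(c1cc(CC=C(C)C)c(O[Si](C(C)C)(C(C)C)C(C)C)cc1OC)C2=O | intermediate
21 | tert-butylchlorodimethylsilane | CC(C)(C)[Si](C)(C)Cl | starting material
22 | racemic 5-[(tert-butyldimethylsilyl)oxy]-7-methoxy-3-{2-methoxy-5-(3-methylbut-2-en-1-yl)-4-[(triisopropylsilyl)oxy]phenyl}chroman-4-one | COc1cc(O[Si](C)(C)C(C)(C)C)c2c(c1)OCC(c1cc(CC=C(C)C)c(O[Si](C(C)C)(C(C)C)C(C)C)cc1OC)C2=O | intermediate
23 | (3R,4R)-5-[(tert-butyldimethylsilyl)oxy]-7-methoxy-3-{2-methoxy-5-(3-methylbut-2-en-1-yl)-4-[(triisopropylsilyl)oxy]phenyl}chroman-4-ol (3,4-cis) | COc1cc(O[Si](C)(C)C(C)(C)C)c2c(c1)OC[C@@H](c1cc(CC=C(C)C)c(O[Si](C(C)C)(C(C)C)C(C)C)cc1OC)[C@H]2O | intermediate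
24 | (3R,4R)-3-[4-hydroxy-2-methoxy-5-(3-methylbut-2-en-1-yl)phenyl]-7-methoxychroman-4,5-diol (3,4-cis; CNP0265409.1) | COc1cc(O)c2c(c1)OC[C@@H](c1cc(CC=C(C)C)c(O)cc1OC)[C@H]2O | target

Total step count: 11. Longest linear sequence: 10 steps (steps 1 to 6 and 8 to 11; step 7 prepares the diene on a side branch).

Steps most likely to fail

Step 8 (key step). The push–pull enone may be attacked more slowly than the ketene acetal is hydrolysed or oligomerised, or the first Michael adduct may be trapped on oxygen and not close, so that ring A does not form. The fallback gives up the annulation and makes the C3–aryl bond by Pd-catalysed ketone α-arylation, known for chroman-4-ones. It sets out from aryl bromide 5. Commercial 5,7-dihydroxychroman-4-one is methylated at the non-chelated 7-hydroxyl (MeI, K2CO3, acetone) to 5-hydroxy-7-methoxychroman-4-one F1. F1 is silylated (t-BuMe2SiCl, imidazole, DMF) to 5-[(tert-butyldimethylsilyl)oxy]-7-methoxychroman-4-one F2. F2 is coupled with 5 (Pd(OAc)2, P(t-Bu)3·HBF4, NaOt-Bu, toluene, 60 °C). This should give 22 directly, where the route resumes at step 10.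

Step 5. Proton transfer from the benzylic α-carbon of the ester to the sulfinyl carbanion, or retro-aldol loss of formaldehyde from the alkoxide on warming, may outpace acyl substitution. The fallback reverses the order of the two carbon–carbon bond formations. It sets out from ester 7, which has no β-oxygen. Acylation of PhS(O)CH2Li (2.2 equiv, THF, −78 → 0 °C) by 7 should give 1-Ar-3-(phenylsulfinyl)propan-2-one F3. Its dianion (LiN(i-Pr)2, 2.1 equiv, THF, −78 °C) reacts at the more nucleophilic benzylic γ-carbon, the known site of attack for β-keto sulfoxide dianions. One equivalent of monomeric formaldehyde then gives 11, where the route resumes at step 6.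

Step 10. Hydride transfer to a ketone shielded by the peri silyloxy group may become so slow that conversion stalls, or that the catalyst no longer discriminates between the interconverting C3 enantiomers, with loss of enantio- and diastereocontrol. The fallback replaces catalyst control by substrate control and a physical resolution. It sets out from 22. Reduction with LiBH(s-Bu)3 (THF, −78 °C; aq. NH4Cl) delivers hydride anti to the 3-aryl group and should give the racemic cis alcohol, rac-(3R*,4R*)-5-[(tert-butyldimethylsilyl)oxy]-7-methoxy-3-Ar-chroman-4-ol F4. Preparative chromatography of F4 on a chiral stationary phase then gives 23, where the route resumes at step 11.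

Further compounds
F1 | step 8 | 5-hydroxy-7-methoxychroman-4-one | COc1cc(O)c2c(c1)OCCC2=O
F2 | step 8 | 5-[(tert-butyldimethylsilyl)oxy]-7-methoxychroman-4-one | COc1cc(O[Si](C)(C)C(C)(C)C)c2c(c1)OCCC2=O
F3 | step 5 | 1-{2-methoxy-5-(3-methylbut-2-en-1-yl)-4-[(triisopropylsilyl)oxy]phenyl}-3-(phenylsulfinyl)propan-2-one | O=C(CS(=O)c1ccccc1)Cc1cc(CC=C(C)C)c(O[Si](C(C)C)(C(C)C)C(C)C)cc1OC
F4 | step 10 | racemic cis 5-[(tert-butyldimethylsilyl)oxy]-7-methoxy-3-Ar-chroman-4-ol (racemate, one enantiomer drawn) | COc1cc(O[Si](C)(C)C(C)(C)C)c2c(c1)OC[C@@H](c1cc(CC=C(C)C)c(O[Si](C(C)C)(C(C)C)C(C)C)cc1OC)[C@H]2O
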